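The cyclohexene core is read as an oxidised benzene ring. The cis C1–O/C2–O pair, flanked by C3–O, C6–O and the C4=C5 alkene, is the cis-dihydrodiol of a halobenzene whose halogen sits on C6. Toluene dioxygenase converts plain bromobenzene in one operation into the enantiopure (1S,2S) bromodiene diol, forming both C–O bonds and both stereocentres with dearomatisation. After acetonide protection, singlet oxygen adds anti to the acetonide, which sets C3–O and unmasks the C6 ketone. Baylis–Hillman hydroxymethylation with formaldehyde, Luche reduction, Mitsunobu benzoylation with inversion and an orthoacetate monoacetylation complete the target.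

Key step: step 1

Remark on numbering: in every compound the ring atoms are C1 (CHOAc in the target), C2 and C3 (CHOH), C4=C5 (C5 bears C7) and C6 (CHOBz). "Upper face" is the face of the C1 and C2 oxygens; "lower face" is the opposite one.
Assumption: the whole-cell oxidation is counted as one step and is run in a recombinant host that expresses toluene dioxygenase but no cis-diol dehydrogenase.

Step 1
Reactants: 1 bromobenzene
Product: 2 (1S,2S)-3-bromocyclohexa-3,5-diene-1,2-diol
Conditions: E. coli JM109(pDTG601) whole cells expressing toluene dioxygenase, IPTG induction, glucose feed, air, mineral medium pH 7, 30–37 °C; EtOAc extraction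
Reagents that add atoms: dioxygen, O=O
Why: The Rieske [2Fe-2S] cluster passes two electrons from NADH to the mononuclear non-heme iron site, where O2 is bound and both oxygen atoms are delivered to the same face of the arene bond next to the bromine-bearing carbon, so the C1–O and C2–O bonds of the target form in one event with loss of aromaticity. The closest known reaction type is the whole-cell cis-dihydroxylation of monosubstituted benzenes by toluene dioxygenase, for which halobenzenes are standard substrates. No ring is closed. Both new stereocentres are controlled by the enzyme pocket, which exposes a single arene face and a single ring edge to the iron-bound oxygen and should therefore give the (1S,2S) diol as one enantiomer. The step needs regioselectivity (diol adjacent to bromine) and enantioselectivity, both secured by the way the bromine substituent docks in the active site, and it needs the diol to survive, which the absence of the cis-diol dehydrogenase in the host secures.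

Step 2
Reactants: 2 (1S,2S)-3-bromocyclohexa-3,5-diene-1,2-diol
Product: 3 (3aS,7aS)-4-bromo-2,2-dimethyl-3a,7a-dihydro-1,3-benzodioxole
Conditions: Me2C(OMe)2, pTsOH·H2O (cat.), acetone, rt; used at once
Reagents that add atoms: 2,2-dimethoxypropane, COC(C)(C)OC
Why: Acetonide formation by acid-catalysed transketalisation is fast on the cis-diol, leaves both stereocentres untouched and gives the cis-fused dioxolane that shields the upper face of the diene.

Step 3
Reactants: 3 (3aS,7aS)-4-bromo-2,2-dimethyl-3a,7a-dihydro-1,3-benzodioxole
Product: 6 (3aS,7R,7aS)-7-hydroxy-2,2-dimethyl-7,7a-dihydro-1,3-benzodioxol-4(3aH)-one, via bromo endoperoxide 4 (not isolated), via geminal bromohydrin 5 (not isolated)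
Conditions: O2, hν, tetraphenylporphyrin (cat.), CH2Cl2, −30 °C; then thiourea, MeOH, −30 °C → rt
Reagents that add atoms: dioxygen (as singlet oxygen), O=O
Why: Singlet oxygen adds across C3/C6 of the diene in a [4+2] cycloaddition on the face opposite the acetonide, which sets the C3–O bond trans to the C2–O bond, and thiourea reduction of the O–O bond leaves a geminal bromohydrin at C6 that loses HBr to give the C6 ketone conjugated with C4=C5.

Step 4
Reactants: 6 (3aS,7R,7aS)-7-hydroxy-2,2-dimethyl-7,7a-dihydro-1,3-benzodioxol-4(3aH)-one
Product: 7 C3 tert-butyldimethylsilyl ether of enone 6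
Conditions: TBSCl, imidazole, DMF, 0 °C → rt
Reagents that add atoms: tert-butyldimethylsilyl chloride, CC(C)(C)[Si](C)(C)Cl
Why: Standard silylation of a secondary alcohol masks the C3 hydroxyl, so that C6 will later carry the only free secondary alcohol, and no stereocentre is affected.

Step 5
Reactants: 7 C3 tert-butyldimethylsilyl ether of enone 6; 8 formaldehyde
Product: 9 C5-hydroxymethyl enone (C7-OH, C6 ketone, C3-OTBS, C1/C2 acetonide)
Conditions: aq. CH2O (37%), DMAP (0.3 equiv), THF/H2O, rt
Reagents that add atoms: formaldehyde (compound 8), C=O
Why: In this Morita–Baylis–Hillman reaction DMAP adds reversibly to C4, the enolate so formed is trapped at C5 by formaldehyde and DMAP is expelled again, a sequence known for 4-silyloxycyclohex-2-enones with aqueous formaldehyde; no stereocentre is formed and C1 cannot epimerise without breaking the cis ring fusion.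

Step 6
Reactants: 9 C5-hydroxymethyl enone
Product: 10 C6,C7 diol with the C6 hydroxyl on the upper face (cis to the C1 oxygen)
Conditions: NaBH4, CeCl3·7H2O, MeOH, −78 °C → −40 °C
Reagents that add atoms: none
Why: Luche reduction gives 1,2-addition to the enone, and hydride should enter C6 from the lower face, away from the adjacent C1–O bond of the cis-fused acetonide, so the new C6 hydroxyl is cis to the C1 oxygen, which is the epimer the later inversion needs.

Step 7
Reactants: 10 C6,C7 diol
Product: 11 C7 benzoate with free C6 hydroxyl (upper face)
Conditions: BzCl (1.05 equiv), pyridine, CH2Cl2, −40 °C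
Reagents that add atoms: benzoyl chloride, O=C(Cl)c1ccccc1
Why: Acylation with one equivalent of benzoyl chloride at low temperature distinguishes the unhindered primary allylic C7 alcohol from the C6 alcohol, which is secondary and flanked by the acetonide and the trisubstituted alkene; no stereocentre is affected.

Step 8
Reactants: 11 C7 benzoate with free C6 hydroxyl; 12 benzoic acid
Product: 13 C6,C7 dibenzoate with the C6 benzoate on the lower face (trans to the C1 oxygen), C3-OTBS, C1/C2 acetonide
Conditions: PhCO2H, PPh3, DIAD, THF, 0 °C → rt
Reagents that add atoms: benzoic acid (compound 12), OC(=O)c1ccccc1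
Why: In this Mitsunobu reaction the C6 alcohol is activated as its alkoxyphosphonium salt and displaced by benzoate in an SN2 process from the open lower face (the C1–H side), so C6 is inverted and the benzoate ends up trans to the C1 oxygen.

Step 9
Reactants: 13 C6,C7 dibenzoate
Product: 14 C1,C2,C3 triol bearing the C6 and C7 benzoates
Conditions: TFA/H2O (9:1), 0 °C → rt
Reagents that add atoms: none
Why: Aqueous acid hydrolyses the isopropylidene ketal and the allylic silyl ether in one operation (acetal hydrolysis and protodesilylation), while the benzoates are stable to acid at this temperature and no C–O bond at a stereocentre is broken.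

Step 10
Reactants: 14 C1,C2,C3 triol
Product: 16 [(3R,4S,5S,6S)-5-acetoxy-6-(benzoyloxy)-3,4-dihydroxycyclohex-1-en-1-yl]methyl benzoate (target CNP0213675.1), via cyclic orthoacetate 15 (not isolated)
Conditions: MeC(OMe)3, camphorsulfonic acid (cat.), MeCN, rt; then AcOH/H2O (4:1), rt
Reagents that add atoms: trimethyl orthoacetate, COC(C)(OC)OC; water, O
Why: In this orthoester-mediated monoacylation the five-membered cyclic orthoacetate can only bridge the cis C1/C2 oxygens (as in the selective orthoester formation of cis-diols in sugar triols), and mild acid hydrolysis should open it to the axial acetate, which is the C1 ester because allylic 1,2-strain with the C5 substituent holds the C6 benzoate pseudoaxial and therefore the C1–O bond axial; no stereocentre is touched.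

Compound list
1 | bromobenzene | Brc1ccccc1 | starting material
2 | (1S,2S)-3-bromocyclohexa-3,5-diene-1,2-diol | O[C@H]1[C@@H](O)C=CC=C1Br | intermediate
3 | (3aS,7aS)-4-bromo-2,2-dimethyl-3a,7a-dihydro-1,3-benzodioxole (acetonide of 2) | CC1(C)O[C@H]2[C@@H](O1)C=CC=C2Br | intermediate
4 | bromo endoperoxide: C1/C2 acetonide, O–O bridge from C3 to C6 on the lower face, Br on C6, C4=C5 alkene | CC1(C)O[C@H]2[C@@H](O1)[C@@H]3OO[C@@]2(Br)C=C3 | intermediate (not isolated)
5 | geminal bromohydrin: C1/C2 acetonide, C3-OH and C6-OH on the lower face, Br on C6 (upper face), C4=C5 alkene | CC1(C)O[C@H]2[C@@H](O1)[C@H](O)C=C[C@@]2(O)Br | intermediate (not isolated)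
6 | (3aS,7R,7aS)-7-hydroxy-2,2-dimethyl-7,7a-dihydro-1,3-benzodioxol-4(3aH)-one (C6 ketone, C4=C5, C3-OH trans to the acetonide) | CC1(C)O[C@H]2[C@@H](O1)[C@H](O)C=CC2=O | intermediate
7 | C3 tert-butyldimethylsilyl ether of 6 | CC1(C)O[C@H]2[C@@H](O1)[C@H](O[Si](C)(C)C(C)(C)C)C=CC2=O | intermediate
8 | formaldehyde | C=O | starting material
9 | C5-hydroxymethyl enone (C6 ketone, C3-OTBS, C1/C2 acetonide) | CC1(C)O[C@H]2[C@@H](O1)[C@H](O[Si](C)(C)C(C)(C)C)C=C(CO)C2=O | intermediate
10 | C6,C7 diol, C6-OH on the upper face (cis to C1–O), C3-OTBS, C1/C2 acetonide | CC1(C)O[C@H]2[C@@H](O1)[C@H](O[Si](C)(C)C(C)(C)C)C=C(CO)[C@H]2O | intermediate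
11 | C7 benzoate of 10, C6-OH free on the upper face | CC1(C)O[C@H]2[C@@H](O1)[C@H](O[Si](C)(C)C(C)(C)C)C=C(COC(=O)c1ccccc1)[C@H]2O | intermediate
12 | benzoic acid | OC(=O)c1ccccc1 | starting material
13 | C6,C7 dibenzoate, C6-OBz on the lower face (trans to C1–O), C3-OTBS, C1/C2 acetonide | CC1(C)O[C@H]2[C@@H](O1)[C@H](O[Si](C)(C)C(C)(C)C)C=C(COC(=O)c1ccccc1)[C@@H]2OC(=O)c1ccccc1 | intermediate
14 | [(3R,4S,5S,6S)-6-(benzoyloxy)-3,4,5-trihydroxycyclohex-1-en-1-yl]methyl benzoate (C1,C2,C3 triol) | O[C@H]1[C@@H](O)[C@H](O)C=C(COC(=O)c2ccccc2)[C@@H]1OC(=O)c1ccccc1 | intermediate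
15 | cyclic orthoacetate (2-methoxy-2-methyl-1,3-dioxolane) across the C1 and C2 oxygens of 14, both epimers at the orthoester carbon, C3-OH free | COC1(C)O[C@H]2[C@@H](O1)[C@H](O)C=C(COC(=O)c1ccccc1)[C@@H]2OC(=O)c1ccccc1 | intermediate (not isolated)
16 | [(3R,4S,5S,6S)-5-acetoxy-6-(benzoyloxy)-3,4-dihydroxycyclohex-1-en-1-yl]methyl benzoate | CC(=O)O[C@H]1[C@@H](O)[C@H](O)C=C(COC(=O)c2ccccc2)[C@@H]1OC(=O)c1ccccc1 | target

Total step count: 10. Longest linear sequence: 10 steps, from bromobenzene 1 to target 16.

Steps most likely to fail

Step 10. The orthoester may open toward the C2 ester, the acetyl group may migrate between the cis C1 and C2 oxygens, or the free C3 hydroxyl may be partly acetylated through an acyclic mixed orthoester. The fallback blocks C2 and C3 before acylation. It sets out from triol 14: butane-2,3-dione, HC(OMe)3 and catalytic camphorsulfonic acid in MeOH should engage only the trans-diequatorial C2/C3 diol and give the C2/C3 butane-2,3-diacetal F1, in which only the C1 hydroxyl is free. Ac2O, pyridine and catalytic DMAP then give the C1 acetate F2. TFA/H2O at 0 °C removes the diacetal, and the route is rejoined at target 16.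

Step 5. Conjugate addition of DMAP at C4, next to the silyloxy-bearing C3, may be slow. Prolonged exposure to base could then lead to β-elimination of the C2 oxygen and aromatisation. The fallback brings in C7 by cross-coupling instead. It sets out from enone 7: I2 and pyridine in CH2Cl2 should give the α-iodoenone F3. This is coupled in a Stille reaction (Pd(PPh3)4, a zerovalent palladium complex, dioxane, 80 °C) with (tributylstannyl)methanol F4, itself made from Bu3SnH, LiN(iPr)2 and paraformaldehyde (from 8) in THF. The route is rejoined at hydroxymethyl enone 9.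

Step 8. The activated C6 alcohol may undergo allylic transposition (attack at C4) or elimination toward C1 instead of direct displacement. Participation by the C7 benzoate may also give hydroxy benzoates. These still carry the inverted C6 oxygen and can be converged on 13 with BzCl/pyridine. The fallback separates activation from displacement. It sets out from alcohol 11: MsCl and Et3N in CH2Cl2 at −20 °C give the C6 methanesulfonate F5. This is displaced with inversion by cesium benzoate F6 (PhCO2Cs, from 12 and Cs2CO3) with 18-crown-6 in toluene at 60 °C. The route is rejoined at dibenzoate 13.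

Further compounds
F1 | step 10 | C2/C3 butane-2,3-diacetal of triol 14 (trans-fused 2,3-dimethoxy-2,3-dimethyl-1,4-dioxane, both OMe axial), C1-OH free | O[C@H]1[C@@H](O[C@](C)(OC)[C@@](C)(OC)O2)[C@H]2C=C(COC(=O)c2ccccc2)[C@@H]1OC(=O)c1ccccc1
F2 | step 10 | C1 acetate of F1 | CC(=O)O[C@H]1[C@@H](O[C@](C)(OC)[C@@](C)(OC)O2)[C@H]2C=C(COC(=O)c2ccccc2)[C@@H]1OC(=O)c1ccccc1
F3 | step 5 | C5-iodo enone (α-iodo derivative of 7) | CC1(C)O[C@H]2[C@@H](O1)[C@H](O[Si](C)(C)C(C)(C)C)C=C(I)C2=O
F4 | step 5 | (tributylstannyl)methanol | CCCC[Sn](CCCC)(CCCC)CO
F5 | step 8 | C6 methanesulfonate of 11 (upper face) | CC1(C)O[C@H]2[C@@H](O1)[C@H](O[Si](C)(C)C(C)(C)C)C=C(COC(=O)c1ccccc1)[C@H]2OS(C)(=O)=O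
F6 | step 8 | cesium benzoate | [Cs+].[O-]C(=O)c1ccccc1
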